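**Retrosynthetic overview**

- The strategy rests on the side-chain ketone carbon C1''. It sits between pyridone C3 (flanked by the C2 lactam carbonyl and the C4 oxygen) and the C2''=C3'' alkene of the trienoyl chain. Both bonds to C1'' are cut together, giving a 3-iodopyridone, carbon monoxide and a (1E,3E,5E)-trienylstannane (carbonylative Stille coupling).
- Iodopyridone: C3–I by electrophilic iodination; N–O by N-oxidation and [1,4] benzyl shift of a 2,4-bis(benzyloxy)pyridine; C5–C1' by aryllithium addition to 4-silyloxycyclohexanone.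
- Stannane: C2''=C3'' by chromium stannyl-olefination of a dienal; C6''=C7'' (with C4''=C5'') by vinylogous Horner–Wadsworth–Emmons olefination; C8'' by auxiliary-controlled hydroxymethylation of a butanoyl imide.
- Rings: none is formed. The pyridine ring (ring A) and the cyclohexane ring (ring B) are bought and only substituted. The route ends with BCl3 debenzylation, then HF·pyridine desilylation.

Key step: step 16

Remark on the chemistry: the cyclohexane-1,4-diol is cis (both hydroxyls on one face, pyridone trans to the secondary hydroxyl), as the target descriptors require. This unit is achiral, so the only absolute stereocentre is C8'' (R). Bn = benzyl, TBS = tert-butyldimethylsilyl.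

**Route**

Step 1
Reactants: 1 5-bromo-2,4-dichloropyridine
Product: 2 2,4-bis(benzyloxy)-5-bromopyridine
Conditions: BnOH, NaH, DMF, 0 → 90 °C
Reagents that add atoms: benzyl alcohol, OCc1ccccc1
Why: Twofold nucleophilic aromatic substitution (SNAr), in which the 2- and 4-chlorides are activated by the ring nitrogen and displaced by benzyloxide, while the 5-bromide at the unactivated position is kept for the later exchange.

Step 2
Reactants: 2 2,4-bis(benzyloxy)-5-bromopyridine; 3 4-[(tert-butyldimethylsilyl)oxy]cyclohexan-1-one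
Product: 5 cis-1-[4,6-bis(benzyloxy)pyridin-3-yl]-4-[(tert-butyldimethylsilyl)oxy]cyclohexan-1-ol (OH cis to OTBS), via 5-lithio-2,4-bis(benzyloxy)pyridine 4 (not isolated)
Conditions: n-BuLi, THF, −78 °C; then 3, −78 → −40 °C; aq NH4Cl
Reagents that add atoms: none
Why: Bromine–lithium exchange at −78 °C outruns benzylic deprotonation, and 1,2-addition of the bulky ortho-alkoxy aryllithium should occur mainly along the equatorial trajectory of the conformer with equatorial OTBS, placing the aryl group trans to OTBS and the new hydroxyl cis to it; the trans-diol isomer is removed by chromatography.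

Step 3
Reactants: 5 cis-1-[4,6-bis(benzyloxy)pyridin-3-yl]-4-[(tert-butyldimethylsilyl)oxy]cyclohexan-1-ol
Product: 6 2,4-bis(benzyloxy)-5-{cis-1-hydroxy-4-[(tert-butyldimethylsilyl)oxy]cyclohexyl}pyridine 1-oxide
Conditions: mCPBA, NaHCO3, CH2Cl2, 0 °C → rt
Reagents that add atoms: 3-chloroperoxybenzoic acid (mCPBA), OOC(=O)c1cccc(Cl)c1
Why: Peracid N-oxidation at the pyridine nitrogen, the most nucleophilic site of the electron-rich dialkoxypyridine; silyl ether, benzyl ethers and tertiary alcohol are inert under bicarbonate buffering.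

Step 4
Reactants: 6 2,4-bis(benzyloxy)-5-{cis-1-hydroxy-4-[(tert-butyldimethylsilyl)oxy]cyclohexyl}pyridine 1-oxide
Product: 7 1,4-bis(benzyloxy)-5-{cis-1-hydroxy-4-[(tert-butyldimethylsilyl)oxy]cyclohexyl}pyridin-2(1H)-one
Conditions: toluene, 110 °C, degassed
Reagents that add atoms: none
Why: Thermal [1,4]-sigmatropic O-to-O benzyl shift of a 2-benzyloxypyridine N-oxide moves the C2 benzyl group onto the N-oxide oxygen and unveils the pyridone carbonyl, while the 4-benzyloxy group has no N–O partner within reach and stays.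

Step 5
Reactants: 7 1,4-bis(benzyloxy)-5-{cis-1-hydroxy-4-[(tert-butyldimethylsilyl)oxy]cyclohexyl}pyridin-2(1H)-one
Product: 8 1,4-bis(benzyloxy)-3-iodo-5-{cis-1-hydroxy-4-[(tert-butyldimethylsilyl)oxy]cyclohexyl}pyridin-2(1H)-one
Conditions: NIS, MeCN, rt, dark
Reagents that add atoms: N-iodosuccinimide, O=C1CCC(=O)N1I
Why: Electrophilic iodination at C3, the only free nucleophilic ring carbon (α-carbon of the vinylogous ester formed by C4–OBn and the lactam; C5 is substituted and C6 is electron-poor).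

Step 6
Reactants: 9 (R)-4-benzyloxazolidin-2-one; 10 butanoyl chloride
Product: 12 (R)-4-benzyl-3-butanoyloxazolidin-2-one, via N-lithio-(R)-4-benzyloxazolidin-2-one 11 (not isolated)
Conditions: n-BuLi, THF, −78 °C; then 10, −78 → 0 °C
Reagents that add atoms: none
Why: N-Acylation of the lithiated oxazolidinone by the acid chloride, the standard loading of an Evans auxiliary.

Step 7
Reactants: 12 (R)-4-benzyl-3-butanoyloxazolidin-2-one; 13 1,3,5-trioxane
Product: 15 (R)-4-benzyl-3-[(S)-2-(hydroxymethyl)butanoyl]oxazolidin-2-one, via trichlorotitanium (Z)-enolate of the imide 14 (not isolated)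
Conditions: TiCl4, i-Pr2NEt, CH2Cl2, 0 °C; then 13, TiCl4, 0 °C
Reagents that add atoms: none
Why: Evans hydroxymethylation, in which the chelated chlorotitanium Z-enolate is attacked by TiCl4-activated trioxane (a formaldehyde equivalent) on the face opposite the C4 benzyl group of the (R)-auxiliary; this sets the future C8'' centre (S in the imide, R in the target after the change of CIP priorities).

Step 8
Reactants: 15 (R)-4-benzyl-3-[(S)-2-(hydroxymethyl)butanoyl]oxazolidin-2-one
Product: 16 (R)-4-benzyl-3-[(S)-2-{[(tert-butyldimethylsilyl)oxy]methyl}butanoyl]oxazolidin-2-one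
Conditions: TBSCl, imidazole, DMF, rt
Reagents that add atoms: tert-butyldimethylsilyl chloride, CC(C)(C)[Si](C)(C)Cl
Why: Silylation of the only free hydroxyl, a primary alcohol, under imidazole catalysis.

Step 9
Reactants: 16 (R)-4-benzyl-3-[(S)-2-{[(tert-butyldimethylsilyl)oxy]methyl}butanoyl]oxazolidin-2-one
Product: 17 (R)-2-{[(tert-butyldimethylsilyl)oxy]methyl}butan-1-ol
Conditions: LiBH4, MeOH, THF, 0 °C
Reagents that add atoms: none
Why: Reductive cleavage of the N-acyloxazolidinone by LiBH4 at the exocyclic carbonyl gives the primary alcohol and returns the auxiliary; at 0 °C the 1,3-silyl migration that would erode the ee of this pseudo-symmetric diol monoether is not expected to compete.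

Step 10
Reactants: 17 (R)-2-{[(tert-butyldimethylsilyl)oxy]methyl}butan-1-ol
Product: 18 (S)-2-{[(tert-butyldimethylsilyl)oxy]methyl}butanal
Conditions: TEMPO (cat.), PhI(OAc)2, CH2Cl2, rt; used at once
Reagents that add atoms: none
Why: TEMPO-catalysed oxidation with PhI(OAc)2 stops at the aldehyde under near-neutral conditions, so the α-stereocentre is not epimerised and the β-silyloxy group is not eliminated.

Step 11
Reactants: 18 (S)-2-{[(tert-butyldimethylsilyl)oxy]methyl}butanal; 19 triethyl (E)-4-phosphonocrotonate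
Product: 21 ethyl (2E,4E,6R)-6-{[(tert-butyldimethylsilyl)oxy]methyl}octa-2,4-dienoate, via lithiated phosphonocrotonate 20 (not isolated)
Conditions: LiHMDS, THF, −78 °C; then 18, −78 → 0 °C
Reagents that add atoms: none
Why: Vinylogous Horner–Wadsworth–Emmons olefination, in which the stabilised phosphonate anion adds at low temperature without enolising the α-branched aldehyde and forms the new alkene E, the second E alkene coming from the reagent.

Step 12
Reactants: 21 ethyl (2E,4E,6R)-6-{[(tert-butyldimethylsilyl)oxy]methyl}octa-2,4-dienoate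
Product: 22 (2E,4E,6R)-6-{[(tert-butyldimethylsilyl)oxy]methyl}octa-2,4-dien-1-ol
Conditions: DIBAL-H, CH2Cl2, −78 °C; aq potassium sodium tartrate
Reagents that add atoms: none
Why: 1,2-Reduction of the conjugated ester to the allylic alcohol by diisobutylaluminium hydride, which leaves the diene and the silyl ether untouched.

Step 13
Reactants: 22 (2E,4E,6R)-6-{[(tert-butyldimethylsilyl)oxy]methyl}octa-2,4-dien-1-ol
Product: 23 (2E,4E,6R)-6-{[(tert-butyldimethylsilyl)oxy]methyl}octa-2,4-dienal
Conditions: MnO2, CH2Cl2, rt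
Reagents that add atoms: none
Why: Chemoselective MnO2 oxidation of an allylic alcohol to the dienal, without over-oxidation or alkene isomerisation.

Step 14
Reactants: 24 dibromomethane; 25 tributyltin chloride
Product: 27 tributyl(dibromomethyl)stannane, via dibromomethyllithium 26 (not isolated)
Conditions: LDA, THF/Et2O, −95 °C; then 25, −95 °C → rt
Reagents that add atoms: none
Why: Deprotonation of CH2Br2 by lithium diisopropylamide gives dibromomethyllithium, which substitutes chloride at tin before it can decompose by α-elimination.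

Step 15
Reactants: 23 (2E,4E,6R)-6-{[(tert-butyldimethylsilyl)oxy]methyl}octa-2,4-dienal; 27 tributyl(dibromomethyl)stannane
Product: 29 tert-butyl(dimethyl){[(2R,3E,5E,7E)-2-ethyl-8-(tributylstannyl)octa-3,5,7-trien-1-yl]oxy}silane, via gem-dichromio(tributylstannyl)methane 28 (not isolated)
Conditions: CrCl2, LiI, THF/DMF, rt, dark; chromatography on Et3N-deactivated silica
Reagents that add atoms: none
Why: Chromium-mediated stannyl-olefination (Hodgson variant of the Takai olefination), in which CrCl2 reduces 27 to a geminal dichromium reagent that adds to the aldehyde and eliminates to give the E-alkenylstannane; the remote stereocentre and the existing E,E-diene are not involved.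

Step 16
Reactants: 8 1,4-bis(benzyloxy)-3-iodo-5-{cis-1-hydroxy-4-[(tert-butyldimethylsilyl)oxy]cyclohexyl}pyridin-2(1H)-one; 29 tert-butyl(dimethyl){[(2R,3E,5E,7E)-2-ethyl-8-(tributylstannyl)octa-3,5,7-trien-1-yl]oxy}silane; 30 carbon monoxide
Product: 31 1,4-bis(benzyloxy)-3-[(2E,4E,6E,8R)-8-{[(tert-butyldimethylsilyl)oxy]methyl}deca-2,4,6-trienoyl]-5-{cis-1-hydroxy-4-[(tert-butyldimethylsilyl)oxy]cyclohexyl}pyridin-2(1H)-one
Conditions: Pd2(dba)3 (5 mol %), AsPh3 (40 mol %), CO (3 atm), NMP, 55 °C, dark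
Reagents that add atoms: none
Why: Zerovalent palladium generated from Pd2(dba)3 and AsPh3 adds oxidatively to the C3–I bond of 8, CO inserts into the aryl–palladium bond to give an aroylpalladium iodide, 29 transfers its terminal alkenyl carbon from tin with retention of the E geometry, and reductive elimination releases ketone 31, so that C3–C1'' and C1''–C2'' are both made in one operation. This is a carbonylative Stille coupling of an aryl iodide with an alkenylstannane, a known way to aryl alkenyl ketones. No ring is closed and no stereocentre is created; because the medium is neutral and no enolate is involved, neither C8'' nor the all-E triene is put at risk. The selectivity that matters is CO insertion ahead of direct transmetalation: the arylpalladium centre is flanked by the C2 carbonyl and the C4 benzyloxy group, which slows direct transfer from tin, while CO pressure and the weakly bound AsPh3 ligand favour migratory insertion. The tertiary hydroxyl is meta to C3 and cannot capture the aroylpalladium intramolecularly.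

Step 17
Reactants: 31 1,4-bis(benzyloxy)-3-[(2E,4E,6E,8R)-8-{[(tert-butyldimethylsilyl)oxy]methyl}deca-2,4,6-trienoyl]-5-{cis-1-hydroxy-4-[(tert-butyldimethylsilyl)oxy]cyclohexyl}pyridin-2(1H)-one
Product: 32 1,4-dihydroxy-3-[(2E,4E,6E,8R)-8-{[(tert-butyldimethylsilyl)oxy]methyl}deca-2,4,6-trienoyl]-5-{cis-1-hydroxy-4-[(tert-butyldimethylsilyl)oxy]cyclohexyl}pyridin-2(1H)-one
Conditions: BCl3, C6HMe5, CH2Cl2, −78 → −40 °C; then MeOH, −78 °C; pH 5 buffer; used crude
Reagents that add atoms: none
Why: Lewis-acid debenzylation with BCl3 and pentamethylbenzene as benzyl-cation scavenger, in which both benzyloxy groups sit next to a carbonyl (C4–O beside the C3 acyl group, N–O beside C2=O) so that chelation-assisted cleavage should proceed at low temperature before the tertiary carbinol ionises; any loss of a silyl group here is harmless because step 18 removes both.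

Step 18
Reactants: 32 1,4-dihydroxy-3-[(2E,4E,6E,8R)-8-{[(tert-butyldimethylsilyl)oxy]methyl}deca-2,4,6-trienoyl]-5-{cis-1-hydroxy-4-[(tert-butyldimethylsilyl)oxy]cyclohexyl}pyridin-2(1H)-one
Product: 33 1,4-dihydroxy-5-(cis-1,4-dihydroxycyclohexyl)-3-[(2E,4E,6E,8R)-8-(hydroxymethyl)deca-2,4,6-trienoyl]pyridin-2(1H)-one
Conditions: HF·pyridine, pyridine, THF, 0 °C → rt; reversed-phase chromatography, dark
Reagents that add atoms: none
Why: Fluoride-mediated cleavage of both Si–O bonds by pyridine-buffered HF, mild enough for the trienone, the acidic hydroxypyridone and the tertiary alcohol.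

**Compound list**

1 | 5-bromo-2,4-dichloropyridine | Clc1cc(Cl)c(Br)cn1 | starting material
2 | 2,4-bis(benzyloxy)-5-bromopyridine | Brc1cnc(OCc2ccccc2)cc1OCc1ccccc1 | intermediate
3 | 4-[(tert-butyldimethylsilyl)oxy]cyclohexan-1-one | CC(C)(C)[Si](C)(C)OC1CCC(=O)CC1 | starting material
4 | 5-lithio-2,4-bis(benzyloxy)pyridine (formed in the flask) | [Li]c1cnc(OCc2ccccc2)cc1OCc1ccccc1 | intermediate
5 | cis-1-[4,6-bis(benzyloxy)pyridin-3-yl]-4-[(tert-butyldimethylsilyl)oxy]cyclohexan-1-ol | C(c1ccccc1)Oc1cc(OCc2ccccc2)ncc1[C@]3(O)CC[C@@H](O[Si](C)(C)C(C)(C)C)CC3 | intermediate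
6 | 2,4-bis(benzyloxy)-5-{cis-1-hydroxy-4-[(tert-butyldimethylsilyl)oxy]cyclohexyl}pyridine 1-oxide | C(c1ccccc1)Oc1cc(OCc2ccccc2)[n+]([O-])cc1[C@]3(O)CC[C@@H](O[Si](C)(C)C(C)(C)C)CC3 | intermediate
7 | 1,4-bis(benzyloxy)-5-{cis-1-hydroxy-4-[(tert-butyldimethylsilyl)oxy]cyclohexyl}pyridin-2(1H)-one | O=c1cc(OCc2ccccc2)c([C@]3(O)CC[C@@H](O[Si](C)(C)C(C)(C)C)CC3)cn1OCc4ccccc4 | intermediate
8 | 1,4-bis(benzyloxy)-3-iodo-5-{cis-1-hydroxy-4-[(tert-butyldimethylsilyl)oxy]cyclohexyl}pyridin-2(1H)-one | O=c1c(I)c(OCc2ccccc2)c([C@]3(O)CC[C@@H](O[Si](C)(C)C(C)(C)C)CC3)cn1OCc4ccccc4 | intermediate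
9 | (R)-4-benzyloxazolidin-2-one | O=C1N[C@H](Cc2ccccc2)CO1 | starting material
10 | butanoyl chloride | CCCC(Cl)=O | starting material
11 | N-lithio-(R)-4-benzyloxazolidin-2-one (formed in the flask) | [Li+].O=C1[N-][C@H](Cc2ccccc2)CO1 | intermediate
12 | (R)-4-benzyl-3-butanoyloxazolidin-2-one | CCCC(=O)N1[C@H](Cc2ccccc2)COC1=O | intermediate
13 | 1,3,5-trioxane | C1OCOCO1 | starting material
14 | trichlorotitanium (Z)-enolate of 12 (formed in the flask) | CC/C=C(\O[Ti](Cl)(Cl)Cl)N1[C@H](Cc2ccccc2)COC1=O | intermediate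
15 | (R)-4-benzyl-3-[(S)-2-(hydroxymethyl)butanoyl]oxazolidin-2-one | CC[C@@H](CO)C(=O)N1[C@H](Cc2ccccc2)COC1=O | intermediate
16 | (R)-4-benzyl-3-[(S)-2-{[(tert-butyldimethylsilyl)oxy]methyl}butanoyl]oxazolidin-2-one | CC[C@@H](CO[Si](C)(C)C(C)(C)C)C(=O)N1[C@H](Cc2ccccc2)COC1=O | intermediate
17 | (R)-2-{[(tert-butyldimethylsilyl)oxy]methyl}butan-1-ol | CC[C@H](CO)CO[Si](C)(C)C(C)(C)C | intermediate
18 | (S)-2-{[(tert-butyldimethylsilyl)oxy]methyl}butanal | CC[C@H](C=O)CO[Si](C)(C)C(C)(C)C | intermediate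
19 | triethyl (E)-4-phosphonocrotonate | CCOC(=O)/C=C/CP(=O)(OCC)OCC | starting material
20 | lithiated triethyl 4-phosphonocrotonate (formed in the flask) | [Li+].CCOC(=O)/C=C/[CH-]P(=O)(OCC)OCC | intermediate
21 | ethyl (2E,4E,6R)-6-{[(tert-butyldimethylsilyl)oxy]methyl}octa-2,4-dienoate | CC[C@H](/C=C/C=C/C(=O)OCC)CO[Si](C)(C)C(C)(C)C | intermediate
22 | (2E,4E,6R)-6-{[(tert-butyldimethylsilyl)oxy]methyl}octa-2,4-dien-1-ol | CC[C@H](/C=C/C=C/CO)CO[Si](C)(C)C(C)(C)C | intermediate
23 | (2E,4E,6R)-6-{[(tert-butyldimethylsilyl)oxy]methyl}octa-2,4-dienal | CC[C@H](/C=C/C=C/C=O)CO[Si](C)(C)C(C)(C)C | intermediate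
24 | dibromomethane | BrCBr | starting material
25 | tributyltin chloride | CCCC[Sn](Cl)(CCCC)CCCC | starting material
26 | dibromomethyllithium (formed in the flask) | [Li]C(Br)Br | intermediate
27 | tributyl(dibromomethyl)stannane | CCCC[Sn](CCCC)(CCCC)C(Br)Br | intermediate
28 | gem-dichromio(tributylstannyl)methane, bis(dichlorochromium) reagent (formed in the flask) | CCCC[Sn](CCCC)(CCCC)C([Cr](Cl)Cl)[Cr](Cl)Cl | intermediate
29 | tert-butyl(dimethyl){[(2R,3E,5E,7E)-2-ethyl-8-(tributylstannyl)octa-3,5,7-trien-1-yl]oxy}silane | CC[C@H](/C=C/C=C/C=C/[Sn](CCCC)(CCCC)CCCC)CO[Si](C)(C)C(C)(C)C | intermediate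
30 | carbon monoxide | [C-]#[O+] | starting material
31 | 1,4-bis(benzyloxy)-3-[(2E,4E,6E,8R)-8-{[(tert-butyldimethylsilyl)oxy]methyl}deca-2,4,6-trienoyl]-5-{cis-1-hydroxy-4-[(tert-butyldimethylsilyl)oxy]cyclohexyl}pyridin-2(1H)-one | CC[C@H](/C=C/C=C/C=C/C(=O)c1c(OCc2ccccc2)c([C@]3(O)CC[C@@H](O[Si](C)(C)C(C)(C)C)CC3)cn(OCc4ccccc4)c1=O)CO[Si](C)(C)C(C)(C)C | intermediate
32 | 1,4-dihydroxy-3-[(2E,4E,6E,8R)-8-{[(tert-butyldimethylsilyl)oxy]methyl}deca-2,4,6-trienoyl]-5-{cis-1-hydroxy-4-[(tert-butyldimethylsilyl)oxy]cyclohexyl}pyridin-2(1H)-one | CC[C@H](/C=C/C=C/C=C/C(=O)c1c(O)c([C@]3(O)CC[C@@H](O[Si](C)(C)C(C)(C)C)CC3)cn(O)c1=O)CO[Si](C)(C)C(C)(C)C | intermediate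
33 | 1,4-dihydroxy-5-(cis-1,4-dihydroxycyclohexyl)-3-[(2E,4E,6E,8R)-8-(hydroxymethyl)deca-2,4,6-trienoyl]pyridin-2(1H)-one | CC[C@H](/C=C/C=C/C=C/C(=O)c1c(O)c([C@]2(O)CC[C@@H](O)CC2)cn(O)c1=O)CO | target

**Step count**

Total: 18 steps. Longest linear sequence: 12 steps (steps 6–13, 15, 16, 17, 18, from 9 and 10 to 33).

**Steps most likely to fail**

1. Step 16 (carbonylative coupling). Direct, non-carbonylative coupling may outrun CO insertion at the hindered C3 position. The trienylstannane may also be consumed by protodestannylation or homocoupling, and prolonged heating with palladium may scramble the triene geometry.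
Fallback, setting out from 23 and 8 and returning at 31: dienal 23 is homologated with (triphenylphosphoranylidene)acetaldehyde in toluene at 70 °C to (2E,4E,6E,8R)-8-{[(tert-butyldimethylsilyl)oxy]methyl}deca-2,4,6-trienal F1. Iodide 8 is converted into its C3 magnesium reagent by iodine–magnesium exchange (i-PrMgCl·LiCl, 2.2 equiv, the first equivalent deprotonating the tertiary hydroxyl, THF, −40 °C) and added to F1. This gives 1,4-bis(benzyloxy)-3-[(2E,4E,6E,8R)-8-{[(tert-butyldimethylsilyl)oxy]methyl}-1-hydroxydeca-2,4,6-trienyl]-5-{cis-1-hydroxy-4-[(tert-butyldimethylsilyl)oxy]cyclohexyl}pyridin-2(1H)-one F2 as a mixture of carbinol epimers. Oxidation of this doubly activated secondary alcohol with MnO2 in CH2Cl2 gives 31.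

2. Step 17 (debenzylation). The Lewis acid may ionise the tertiary, pyridone-activated cyclohexanol, leading to chloride formation or dehydration. Benzyl cations or HCl may also add to the trienone.
Fallback, setting out from 7 and returning at 32: the benzyl groups are exchanged before any alkene is present. Hydrogenolysis of 7 (H2, palladium on carbon, EtOAc) gives 1,4-dihydroxy-5-{cis-1-hydroxy-4-[(tert-butyldimethylsilyl)oxy]cyclohexyl}pyridin-2(1H)-one F3. Alkylation of both acidic hydroxyls with 4-methoxybenzyl chloride and K2CO3 in DMF gives 1,4-bis[(4-methoxybenzyl)oxy]-5-{cis-1-hydroxy-4-[(tert-butyldimethylsilyl)oxy]cyclohexyl}pyridin-2(1H)-one F4. NIS in MeCN gives the 3-iodo derivative of the bis(4-methoxybenzyl) pyridone F5. Carbonylative Stille coupling of F5 with 29 and 30 under the conditions of step 16 gives the bis(4-methoxybenzyl) analogue of 31 F6. Dilute TFA with anisole in CH2Cl2 at 0 °C then removes the two acid-labile 4-methoxybenzyl groups from the acidic oxygens without a strong Lewis acid and gives 32.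

3. Step 2 (aryllithium addition). Facial selectivity may be poor, with axial attack feeding the trans-diol series, and the aryllithium may enolise the ketone.
Fallback, setting out from 2 and returning at 5: bromine–lithium exchange of 2 as in step 2 and addition to 1,4-dioxaspiro[4.5]decan-8-one, where no stereochemical question arises, gives 8-[4,6-bis(benzyloxy)pyridin-3-yl]-1,4-dioxaspiro[4.5]decan-8-ol F7. Ketal hydrolysis with dilute aqueous HCl in THF at rt (the protonated pyridine disfavours ionisation of the carbinol) gives 4-[4,6-bis(benzyloxy)pyridin-3-yl]-4-hydroxycyclohexan-1-one F8. NaBH4 in MeOH at −40 °C delivers hydride axially to the conformer with equatorial aryl and should give cis-1-[4,6-bis(benzyloxy)pyridin-3-yl]cyclohexane-1,4-diol F9. TBSCl and imidazole in DMF silylate only the secondary hydroxyl and give 5.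

**Further compounds**

F1 | step 16 | (2E,4E,6E,8R)-8-{[(tert-butyldimethylsilyl)oxy]methyl}deca-2,4,6-trienal | CC[C@H](/C=C/C=C/C=C/C=O)CO[Si](C)(C)C(C)(C)C
F2 | step 16 | 1,4-bis(benzyloxy)-3-[(2E,4E,6E,8R)-8-{[(tert-butyldimethylsilyl)oxy]methyl}-1-hydroxydeca-2,4,6-trienyl]-5-{cis-1-hydroxy-4-[(tert-butyldimethylsilyl)oxy]cyclohexyl}pyridin-2(1H)-one (carbinol epimers) | CC[C@H](/C=C/C=C/C=C/C(O)c1c(OCc2ccccc2)c([C@]3(O)CC[C@@H](O[Si](C)(C)C(C)(C)C)CC3)cn(OCc4ccccc4)c1=O)CO[Si](C)(C)C(C)(C)C
F3 | step 17 | 1,4-dihydroxy-5-{cis-1-hydroxy-4-[(tert-butyldimethylsilyl)oxy]cyclohexyl}pyridin-2(1H)-one | O=c1cc(O)c([C@]3(O)CC[C@@H](O[Si](C)(C)C(C)(C)C)CC3)cn1O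
F4 | step 17 | 1,4-bis[(4-methoxybenzyl)oxy]-5-{cis-1-hydroxy-4-[(tert-butyldimethylsilyl)oxy]cyclohexyl}pyridin-2(1H)-one | O=c1cc(OCc2ccc(OC)cc2)c([C@]3(O)CC[C@@H](O[Si](C)(C)C(C)(C)C)CC3)cn1OCc4ccc(OC)cc4
F5 | step 17 | 3-iodo-1,4-bis[(4-methoxybenzyl)oxy]-5-{cis-1-hydroxy-4-[(tert-butyldimethylsilyl)oxy]cyclohexyl}pyridin-2(1H)-one | O=c1c(I)c(OCc2ccc(OC)cc2)c([C@]3(O)CC[C@@H](O[Si](C)(C)C(C)(C)C)CC3)cn1OCc4ccc(OC)cc4
F6 | step 17 | 1,4-bis[(4-methoxybenzyl)oxy]-3-[(2E,4E,6E,8R)-8-{[(tert-butyldimethylsilyl)oxy]methyl}deca-2,4,6-trienoyl]-5-{cis-1-hydroxy-4-[(tert-butyldimethylsilyl)oxy]cyclohexyl}pyridin-2(1H)-one | CC[C@H](/C=C/C=C/C=C/C(=O)c1c(OCc2ccc(OC)cc2)c([C@]3(O)CC[C@@H](O[Si](C)(C)C(C)(C)C)CC3)cn(OCc4ccc(OC)cc4)c1=O)CO[Si](C)(C)C(C)(C)C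
F7 | step 2 | 8-[4,6-bis(benzyloxy)pyridin-3-yl]-1,4-dioxaspiro[4.5]decan-8-ol | OC1(c2cnc(OCc3ccccc3)cc2OCc4ccccc4)CCC5(CC1)OCCO5
F8 | step 2 | 4-[4,6-bis(benzyloxy)pyridin-3-yl]-4-hydroxycyclohexan-1-one | OC1(c2cnc(OCc3ccccc3)cc2OCc4ccccc4)CCC(=O)CC1
F9 | step 2 | cis-1-[4,6-bis(benzyloxy)pyridin-3-yl]cyclohexane-1,4-diol | C(c1ccccc1)Oc1cc(OCc2ccccc2)ncc1[C@]3(O)CC[C@@H](O)CC3
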